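**Plan**

1. Retrosynthesis: the C2 acetate goes back to a C2 ketone and the C14 acetate to a C14 acetyl group (Baeyer–Villiger). The cyclohexene is then cut at C1–C10 and C13–C14 in one intramolecular Diels–Alder step, which also opens the ten-membered ring.
2. Enabling feature: in ring C1–C10–C11=C12–C13–C14 the double bond lies opposite C1 and C14; C1 is the quaternary fusion carbon bearing C2, and C14 bears oxygen. With C2 as ketone and O14 as acetyl, C1=C14 is a Z-enedione, the oxidised form of a 2-alkyl-3,5-dimethylfuran, and C10=C11(CH3)–C12=C13 is an isoprene-type diene on C9.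
3. Seco chain: furan–C3–C4–C5(=C6)–[γ-lactone C7/C8/C17/C19]–C9(OAc)–diene. It is cut at C5=C6 (Wittig on a sugar lactol), at C8–C17 (aldol on a furanos-3-ulose) and at C10=C11 and C12=C13 (two olefinations).
4. Forward order: L-arabinose → 3-ulose → C8 branch → furanose opened by the C5=C6 Wittig, γ-lactone closes on O7 → diene → furan unmasked to the enedione → six- and ten-membered rings together → oxygen insertion at C14, reduction at C2, acetylation.
5. Stereochemistry: C7 and C9 come from L-arabinose; C8 from addition to the ulose anti to the acetonide; C17 from equilibration on the lactone; C10, C1 and C14 from the cycloaddition (C9 through allylic strain, Z-enedione, tether-enforced exo mode); C14–O by retentive migration; C2 by hydride from the outer face.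

Key step: step 18

Remark: positions are numbered as in the briarane skeleton. C1 (quaternary, CH3 = C15) and C10 are the ring-fusion atoms; C2–C9 complete the ten-membered ring (C16 = CH2OAc on C5); C11 (CH3 = C20) to C14 complete the cyclohexene; C17 (CH3 = C18) and C19 (C=O) complete the lactone. Sugar carbons C1–C5 of L-arabinose become C6–C10. Step 4 is assumed to give both C17 epimers; no ratio is assumed.

**Route**

Step 1
Reactants: 1 L-arabinose
Product: 2 5-O-(tert-butyldiphenylsilyl)-L-arabinofuranose (anomers)
Conditions: TBDPSCl, pyridine, 0 °C to rt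
Reagents that add atoms: tert-butyl(chloro)diphenylsilane, CC(C)(C)[Si](Cl)(c1ccccc1)c1ccccc1
Why: selective silyl ether formation at the only primary hydroxyl; with O5 blocked the sugar can close only as a furanose, and no stereocentre is touched.

Step 2
Reactants: 2 5-O-(tert-butyldiphenylsilyl)-L-arabinofuranose
Product: 3 5-O-(tert-butyldiphenylsilyl)-1,2-O-isopropylidene-β-L-arabinofuranose
Conditions: 2,2-dimethoxypropane, CSA (cat.), acetone, rt
Reagents that add atoms: 2,2-dimethoxypropane, COC(C)(C)OC
Why: acid-catalysed acetal exchange (isopropylidenation) engages the only cis-1,2-diol of the furanose (anomeric OH and O2), which fixes the anomeric centre cis to O2 and leaves the 3-OH, trans to O2, free.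

Step 3
Reactants: 3 5-O-(tert-butyldiphenylsilyl)-1,2-O-isopropylidene-β-L-arabinofuranose
Product: 4 5-O-(tert-butyldiphenylsilyl)-1,2-O-isopropylidene-β-L-threo-pentofuranos-3-ulose
Conditions: Dess–Martin periodinane, CH2Cl2, rt
Reagents that add atoms: none
Why: Dess–Martin oxidation of the only free (secondary) hydroxyl under neutral conditions that should leave the two flanking stereocentres unepimerised.

Step 4
Reactants: 4 the 3-ulose; 5 ethyl propanoate
Product: 7 ethyl 2-[5-O-(tert-butyldiphenylsilyl)-1,2-O-isopropylidene-β-L-lyxofuranos-3-C-yl]propanoate, via lithium enolate of ethyl propanoate 6 (not isolated)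
Conditions: LiN(i-Pr)2, THF, −78 °C; then 4, −78 °C; then AcOH
Reagents that add atoms: none
Why: aldol addition of the ester enolate to the ketone should occur on the face opposite the fused acetonide and the CH2OTBDPS group, which lie on the same side of the bicyclic ulose, so C8 is set with the new hydroxyl cis to O7 (L-lyxo); C17 is not controlled here and is corrected in step 12.

Step 5
Reactants: 7 the branched acetonide
Product: 8 ethyl 2-[5-O-(tert-butyldiphenylsilyl)-L-lyxofuranos-3-C-yl]propanoate (lactol)
Conditions: CF3CO2H–H2O (4:1), 0 °C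
Reagents that add atoms: none
Why: acid hydrolysis of the isopropylidene acetal frees the anomeric and the C7 hydroxyls while the silyl ether and the ester survive; no stereocentre is affected (the anomeric mixture is irrelevant).

Step 6
Reactants: 9 2,4-dimethylfuran; 10 1,3-dibromopropane
Product: 12 2-(3-bromopropyl)-3,5-dimethylfuran, via 5-lithio-2,4-dimethylfuran 11 (not isolated)
Conditions: n-BuLi, THF, 0 °C; then 10 (excess), −78 °C to rt
Reagents that add atoms: none
Why: α-lithiation of the furan at its only free α-position followed by SN2 alkylation, with the dibromide in excess to suppress double substitution.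

Step 7
Reactants: 12 2-(3-bromopropyl)-3,5-dimethylfuran
Product: 13 [3-(3,5-dimethylfuran-2-yl)propyl]triphenylphosphonium bromide
Conditions: PPh3, toluene, reflux
Reagents that add atoms: triphenylphosphine, c1ccc(cc1)P(c1ccccc1)c1ccccc1
Why: SN2 quaternisation of the phosphine by the primary bromide.

Step 8
Reactants: 13 the phosphonium bromide; 14 ethyl formate
Product: 16 4-(3,5-dimethylfuran-2-yl)-2-(triphenylphosphoranylidene)butanal, via phosphonium ylide 15 (not isolated)
Conditions: KOt-Bu, THF, 0 °C; then HCO2Et, 0 °C to rt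
Reagents that add atoms: none
Why: acylation of a phosphorus ylide: the non-stabilised ylide attacks ethyl formate and loss of ethanol gives the stabilised α-formyl ylide.

Step 9
Reactants: 8 the lactol; 16 the formyl ylide
Product: 18 C16-enal γ-lactone 8,9-diol, via open-chain hydroxy enal ester 17 (not isolated)
Conditions: PhCO2H (cat.), toluene, 90 °C; then PPTS (cat.), 50 °C
Reagents that add atoms: none
Why: Wittig olefination of the lactol through its open hydroxy aldehyde form with the stabilised α-branched ylide should give the E-enal (CHO trans to C7) and free O9–H, after which the γ-hydroxy ester lactonises through O7, the lactone with C6 and C9 trans being the thermodynamic one (closure through O9 would put C7 and C10 cis), and this trans-lactone makes conjugate addition of O9–H to the enal impossible.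

Step 10
Reactants: 18 the enal lactone
Product: 19 C16 allylic alcohol (8,9,16-triol)
Conditions: NaBH4, CeCl3·7H2O, MeOH, −78 °C
Reagents that add atoms: none
Why: Luche 1,2-reduction of the enal; the lactone and the silyl ether are inert at this temperature.

Step 11
Reactants: 19 the triol
Product: 20 9,16-diacetate (both C17 epimers)
Conditions: Ac2O, pyridine, DMAP (cat.), CH2Cl2, 0 °C to rt
Reagents that add atoms: acetic anhydride, CC(=O)OC(C)=O
Why: acylation of the primary allylic and the secondary C9 hydroxyl; the tertiary 8-OH is too hindered to react, and acetylation of O9 locks the lactone on O7.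

Step 12
Reactants: 20 the diacetate (C17 epimers)
Product: 21 9,16-diacetate with 17R configuration
Conditions: DBU, toluene, 80 °C
Reagents that add atoms: none
Why: reversible enolisation of the lactone (base-mediated epimerisation under thermodynamic control) should funnel both C17 epimers into the one with the methyl group pseudo-equatorial, trans to the bulky C9 branch and cis to the 8-OH, which is the required 17R isomer.

Step 13
Reactants: 21 the 17R diacetate
Product: 22 C10 primary alcohol
Conditions: HF·pyridine, pyridine, THF, 0 °C to rt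
Reagents that add atoms: none
Why: fluoride-mediated cleavage of the silyl ether under buffered conditions that should not move the acetates or open the furan.

Step 14
Reactants: 22 the C10 alcohol
Product: 23 C10 aldehyde (α-acetoxy aldehyde)
Conditions: Dess–Martin periodinane, pyridine, CH2Cl2, 0 °C
Reagents that add atoms: none
Why: Dess–Martin oxidation under buffered, non-epimerising conditions; the aldehyde is used crude at once.

Step 15
Reactants: 23 the C10 aldehyde; 24 2-(triphenylphosphoranylidene)propanal
Product: 25 (E)-C10=C11 enal (C12 aldehyde)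
Conditions: toluene, 70 °C
Reagents that add atoms: none
Why: Wittig olefination with a stabilised ylide gives the E-enal (C9 trans to CHO, cis to the methyl group that becomes C20) under neutral conditions that should not epimerise C9.

Step 16
Reactants: 25 the enal
Product: 26 furan–diene seco compound
Conditions: Zn, CH2I2, Ti(Oi-Pr)4, THF, rt
Reagents that add atoms: diiodomethane, ICI
Why: Takai methylenation with the non-basic gem-dizinc reagent converts the aldehyde to the terminal alkene without touching acetates, lactone or the free tertiary alcohol and without acyl migration, completing the (E)-2-methyl-1,3-diene.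

Step 17
Reactants: 26 the furan–diene seco compound
Product: 28 Z-enedione triene, via furan endoperoxide 27 (not isolated)
Conditions: O2, visible light, methylene blue (cat.), CH2Cl2, −78 °C; then Me2S, −78 to 0 °C
Reagents that add atoms: dioxygen, O=O
Why: [4+2] cycloaddition of singlet oxygen to the trialkylfuran, which is far more reactive than the acyclic diene or the acetoxy-flanked alkene at −78 °C, gives the endoperoxide, and its reduction with Me2S opens it to the enedione with the Z geometry fixed by the former ring (furan photo-oxygenation).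

Step 18
Reactants: 28 the Z-enedione triene
Product: 29 cycloadduct (C2 ketone, 14α-acetyl)
Conditions: toluene (0.5 mM), BHT (cat.), 80 °C
Reagents that add atoms: none
Why: Heat brings the electron-poor Z-enedione (C1=C14, activated by the C2 ketone and the acetyl group) and the (E)-2-methyl-1,3-diene (C10=C11–C12=C13) of the same chain into a concerted, asynchronous [4+2] cycloaddition in which C13 bonds to the unsubstituted enedione carbon C14 and C10 to C1; the closest known reaction type is the macrocyclising intramolecular Diels–Alder reaction of trienes with enone-type dienophiles that closes eleven- to fourteen-membered carbocycles, and cis-enediones made from furans are established dienophiles. The cyclohexene closes as the [4+2] ring and the ten-membered ring closes through the same C1–C10 bond in the fused (type 1) mode, the eight-atom tether C2–C9 joining dienophile carbon C1 to diene terminus C10. C10 is controlled by C9: allylic 1,3-strain with the C11 methyl group keeps H9 in the diene plane, so the quaternary C8 covers one face and the dienophile should add to the other, with C8 anti to the new C1–C10 bond. C1 and C14 are controlled by the Z geometry of the enedione (C2 and the acetyl carbon end up cis) and by the exo orientation of the C2 carbonyl, which the tether should enforce because the chain can bridge C2 and C8 only around the H10 edge of the diene, giving the trans ring fusion with the C1 methyl group and H14 endo. The step needs ring closure to win over intermolecular cycloaddition (high dilution) and the diene to ignore the nearer C5=C6 alkene; the trans-fused γ-lactone secures the latter, since it holds C6 and C9 anti and a five-membered closure onto C5=C6 would have to be trans-fused to it.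

Step 19
Reactants: 29 the cycloadduct
Product: 30 14-acetate 2-ketone
Conditions: Me3SiOOSiMe3, SnCl4 (cat.), CH2Cl2, −20 to 0 °C; aqueous work-up
Reagents that add atoms: bis(trimethylsilyl) peroxide, C[Si](C)(C)OO[Si](C)(C)C
Why: Baeyer–Villiger oxidation: the silyl peroxide should add to the unhindered methyl ketone and not to the neopentyl-type ring ketone at C2 or to the C=C bonds (no peracid is present), and the secondary C14 migrates in preference to methyl with retention, so the acetyl group becomes the 14α-acetate directly.

Step 20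
Reactants: 30 the 14-acetate 2-ketone
Product: 31 2-alcohol (2S)
Conditions: NaBH4, CeCl3·7H2O, MeOH, −78 to −40 °C
Reagents that add atoms: none
Why: Luche-type ketone reduction: the acetates and the lactone are inert at low temperature, and hydride should add to the outer (Re) face of the C2 carbonyl, the inner face being covered by the C10–C9 side of the ten-membered ring, which places O2 anti to C14 and gives 2S.

Step 21
Reactants: 31 the 2-alcohol
Product: 32 target compound
Conditions: Ac2O, pyridine, DMAP (cat.), CH2Cl2, rt
Reagents that add atoms: acetic anhydride, CC(=O)OC(C)=O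
Why: acylation of the secondary C2 hydroxyl; the tertiary 8-OH stays free, as the target requires.

**Compound list**

1 | L-arabinose (open-chain form shown) | O=C[C@H](O)[C@@H](O)[C@@H](O)CO | starting material
2 | 5-O-(tert-butyldiphenylsilyl)-L-arabinofuranose (anomers) | OC1O[C@@H](CO[Si](c2ccccc2)(c2ccccc2)C(C)(C)C)[C@H](O)[C@H]1O | intermediate
3 | 5-O-(tert-butyldiphenylsilyl)-1,2-O-isopropylidene-β-L-arabinofuranose | CC1(C)O[C@H]2O[C@@H](CO[Si](c3ccccc3)(c3ccccc3)C(C)(C)C)[C@H](O)[C@H]2O1 | intermediate
4 | 5-O-(tert-butyldiphenylsilyl)-1,2-O-isopropylidene-β-L-threo-pentofuranos-3-ulose | CC1(C)O[C@H]2O[C@@H](CO[Si](c3ccccc3)(c3ccccc3)C(C)(C)C)C(=O)[C@H]2O1 | intermediate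
5 | ethyl propanoate | CCC(=O)OCC | starting material
6 | lithium enolate of ethyl propanoate | [Li+].CC=C([O-])OCC | intermediate (not isolated)
7 | ethyl 2-[5-O-(tert-butyldiphenylsilyl)-1,2-O-isopropylidene-β-L-lyxofuranos-3-C-yl]propanoate (C8 set, both C17 epimers) | CC1(C)O[C@H]2O[C@@H](CO[Si](c3ccccc3)(c3ccccc3)C(C)(C)C)[C@](O)(C(C)C(=O)OCC)[C@H]2O1 | intermediate
8 | ethyl 2-[5-O-(tert-butyldiphenylsilyl)-L-lyxofuranos-3-C-yl]propanoate (lactol; anomers, both C17 epimers) | OC1O[C@@H](CO[Si](c2ccccc2)(c2ccccc2)C(C)(C)C)[C@](O)(C(C)C(=O)OCC)[C@H]1O | intermediate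
9 | 2,4-dimethylfuran | Cc1cc(C)co1 | starting material
10 | 1,3-dibromopropane | BrCCCBr | starting material
11 | 5-lithio-2,4-dimethylfuran | [Li]c1oc(C)cc1C | intermediate (not isolated)
12 | 2-(3-bromopropyl)-3,5-dimethylfuran | BrCCCc1oc(C)cc1C | intermediate
13 | [3-(3,5-dimethylfuran-2-yl)propyl]triphenylphosphonium bromide | Cc1cc(C)c(CCC[P+](c2ccccc2)(c2ccccc2)c2ccccc2)o1.[Br-] | intermediate
14 | ethyl formate | O=COCC | starting material
15 | [3-(3,5-dimethylfuran-2-yl)propylidene]triphenylphosphorane | Cc1cc(C)c(CCC=P(c2ccccc2)(c2ccccc2)c2ccccc2)o1 | intermediate (not isolated)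
16 | 4-(3,5-dimethylfuran-2-yl)-2-(triphenylphosphoranylidene)butanal | Cc1cc(C)c(CCC(C=O)=P(c2ccccc2)(c2ccccc2)c2ccccc2)o1 | intermediate
17 | open-chain hydroxy enal ester: C16 aldehyde on C5, C5=C6 with CHO trans to C7, 2-(3,5-dimethylfuran-2-yl)ethyl (C4–C3–furan) on C5, free 7-, 8- and 9-OH, CH(CH3)CO2Et on C8, 10-OTBDPS (both C17 epimers) | O=C/C(CCc1oc(C)cc1C)=C/[C@H](O)[C@@](O)(C(C)C(=O)OCC)[C@@H](O)CO[Si](c1ccccc1)(c1ccccc1)C(C)(C)C | intermediate (not isolated)
18 | C16-enal γ-lactone: as 17 but O7 acylated by C19 (lactone O7–C19–C17–C8–C7, C6 and C9 trans on it), free 8-OH and 9-OH (both C17 epimers) | O=C/C(CCc1oc(C)cc1C)=C/[C@@H]1OC(=O)C(C)[C@@]1(O)[C@@H](O)CO[Si](c1ccccc1)(c1ccccc1)C(C)(C)C | intermediate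
19 | 8,9,16-triol: as 18 with C16 as CH2OH | OC/C(CCc1oc(C)cc1C)=C/[C@@H]1OC(=O)C(C)[C@@]1(O)[C@@H](O)CO[Si](c1ccccc1)(c1ccccc1)C(C)(C)C | intermediate
20 | 9,16-diacetate with free 8-OH and 10-OTBDPS (both C17 epimers) | CC(=O)OC/C(CCc1oc(C)cc1C)=C/[C@@H]1OC(=O)C(C)[C@@]1(O)[C@@H](OC(C)=O)CO[Si](c1ccccc1)(c1ccccc1)C(C)(C)C | intermediate
21 | 9,16-diacetate, 17R (methyl cis to 8-OH, trans to C9) | CC(=O)OC/C(CCc1oc(C)cc1C)=C/[C@@H]1OC(=O)[C@H](C)[C@@]1(O)[C@@H](OC(C)=O)CO[Si](c1ccccc1)(c1ccccc1)C(C)(C)C | intermediate
22 | C10 primary alcohol (9,16-diacetate, free 8-OH) | CC(=O)OC/C(CCc1oc(C)cc1C)=C/[C@@H]1OC(=O)[C@H](C)[C@@]1(O)[C@@H](OC(C)=O)CO | intermediate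
23 | C10 aldehyde (9-acetoxy aldehyde) | CC(=O)OC/C(CCc1oc(C)cc1C)=C/[C@@H]1OC(=O)[C@H](C)[C@@]1(O)[C@@H](OC(C)=O)C=O | intermediate
24 | 2-(triphenylphosphoranylidene)propanal | CC(C=O)=P(c1ccccc1)(c1ccccc1)c1ccccc1 | starting material
25 | (E)-C10=C11 enal: C9–CH=C(CH3)–CHO with C9 trans to CHO | CC(=O)OC/C(CCc1oc(C)cc1C)=C/[C@@H]1OC(=O)[C@H](C)[C@@]1(O)[C@@H](OC(C)=O)/C=C(\C)C=O | intermediate
26 | furan–diene seco compound: C9–CH=C(CH3)–CH=CH2 (E), 3,5-dimethylfuran-2-yl on C3 | CC(=O)OC/C(CCc1oc(C)cc1C)=C/[C@@H]1OC(=O)[C@H](C)[C@@]1(O)[C@@H](OC(C)=O)/C=C(\C)C=C | intermediate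
27 | furan endoperoxide (2,5-epidioxy-2,5-dihydrofuran; bridgehead isomers) | CC(=O)OC/C(CCC12OOC(C)(O1)C=C2C)=C/[C@@H]1OC(=O)[C@H](C)[C@@]1(O)[C@@H](OC(C)=O)/C=C(\C)C=C | intermediate (not isolated)
28 | Z-enedione triene: C3–C2(=O)–C1(CH3)=C14H–C(=O)CH3 with the two carbonyl carbons cis | CC(=O)OC/C(CCC(=O)/C(C)=C\C(C)=O)=C/[C@@H]1OC(=O)[C@H](C)[C@@]1(O)[C@@H](OC(C)=O)/C=C(\C)C=C | intermediate
29 | cycloadduct: bicyclo[8.4.0] core with trans ring fusion, C2 ketone, 14α-acetyl, 9,16-diacetate, 8-OH | CC(=O)OC/C1=C/[C@@H]2OC(=O)[C@H](C)[C@@]2(O)[C@@H](OC(C)=O)[C@H]2C(C)=CC[C@H](C(C)=O)[C@]2(C)C(=O)CC1 | intermediate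
30 | 9,14,16-triacetate 2-ketone | CC(=O)OC/C1=C/[C@@H]2OC(=O)[C@H](C)[C@@]2(O)[C@@H](OC(C)=O)[C@H]2C(C)=CC[C@H](OC(C)=O)[C@]2(C)C(=O)CC1 | intermediate
31 | 9,14,16-triacetate 2,8-diol (2S) | CC(=O)OC/C1=C/[C@@H]2OC(=O)[C@H](C)[C@@]2(O)[C@@H](OC(C)=O)[C@H]2C(C)=CC[C@H](OC(C)=O)[C@]2(C)[C@@H](O)CC1 | intermediate
32 | target: 2,9,14,16-tetraacetate with free 8-OH, (1S,2S,7S,8S,9S,10S,14S,17R), C5=C6 E | CC(=O)OC/C1=C/[C@@H]2OC(=O)[C@H](C)[C@@]2(O)[C@@H](OC(C)=O)[C@H]2C(C)=CC[C@H](OC(C)=O)[C@]2(C)[C@@H](OC(C)=O)CC1 | target

**Count and risks**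

Total step count: 21. Longest linear sequence: 18 steps (steps 1–5 and 9–21); steps 6–8 make the ylide 16.

Steps most likely to fail:

Step 18. The chain may close through the endo transition state or on the C8 face of the diene (poor topicity), or intermolecular cycloaddition may outrun the slow ten-membered closure. The fallback sets out from 26 and comes back at 29; it hands the topicity from the tether to a reagent. The tertiary 8-OH of 26 is capped with Et3SiOTf and 2,6-lutidine to give the 8-O-triethylsilyl furan–diene F1. Photo-oxygenation as in step 17 gives, through the silylated furan endoperoxide F2, the silylated Z-enedione F3. F3 is cyclised at −78 to −20 °C in toluene as its complex with aluminium tris(2,6-diphenylphenoxide), Al(OC6H3Ph2)3. In this Lewis-acid-promoted Diels–Alder reaction the aryloxide pocket around the complexed carbonyl should keep the carbonyl side out from under the diene (exo mode), and the rate gain allows lower temperature and higher dilution. The silylated cycloadduct F4 is then desilylated with HF·pyridine to give 29.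

Step 19. Oxygen may insert at the ring ketone with migration of the quaternary C1 (ring expansion), or the peroxide may attack the C11=C12 bond. The fallback sets out from 29 and comes back at 32; it separates the two ketones before any oxidant is used. The unhindered acetyl group is protected with 1,2-bis(trimethylsilyloxy)ethane and Me3SiOTf (cat.) at −78 °C to give the 14-(2-methyl-1,3-dioxolan-2-yl) 2-ketone F5. Reduction of the C2 ketone as in step 20 gives the dioxolane 2-alcohol F6, and acetylation as in step 21 gives the dioxolane 2-acetate F7. PPTS in wet acetone releases the 14-acetyl 2,9,16-triacetate F8, which no longer holds a second ketone. Its Baeyer–Villiger oxidation under the conditions of step 19 gives 32 directly.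

Step 20. Hydride delivery to the C2 carbonyl of the flexible ten-membered ring may show poor facial selectivity. The fallback sets out from 30 and comes back at 31; it replaces substrate control by reagent control. A CBS reduction with the (R)-configured B-methyl oxazaborolidine and catecholborane in toluene at −78 °C (no hydroboration of the trisubstituted alkenes) is used. The catalyst distinguishes the quaternary C1 side from the C3 methylene side of the carbonyl and should deliver hydride to the Re face whatever the ring conformation. This fallback makes no new compound (F0).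

**Further compounds**

F1 | step 18 | 8-O-triethylsilyl furan–diene seco compound | CC(=O)OC/C(CCc1oc(C)cc1C)=C/[C@@H]1OC(=O)[C@H](C)[C@@]1(O[Si](CC)(CC)CC)[C@@H](OC(C)=O)/C=C(\C)C=C
F2 | step 18 | 8-O-triethylsilyl furan endoperoxide | CC(=O)OC/C(CCC12OOC(C)(O1)C=C2C)=C/[C@@H]1OC(=O)[C@H](C)[C@@]1(O[Si](CC)(CC)CC)[C@@H](OC(C)=O)/C=C(\C)C=C
F3 | step 18 | 8-O-triethylsilyl Z-enedione triene | CC(=O)OC/C(CCC(=O)/C(C)=C\C(C)=O)=C/[C@@H]1OC(=O)[C@H](C)[C@@]1(O[Si](CC)(CC)CC)[C@@H](OC(C)=O)/C=C(\C)C=C
F4 | step 18 | 8-O-triethylsilyl cycloadduct | CC(=O)OC/C1=C/[C@@H]2OC(=O)[C@H](C)[C@@]2(O[Si](CC)(CC)CC)[C@@H](OC(C)=O)[C@H]2C(C)=CC[C@H](C(C)=O)[C@]2(C)C(=O)CC1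
F5 | step 19 | 14-(2-methyl-1,3-dioxolan-2-yl) 2-ketone | CC(=O)OC/C1=C/[C@@H]2OC(=O)[C@H](C)[C@@]2(O)[C@@H](OC(C)=O)[C@H]2C(C)=CC[C@H](C3(C)OCCO3)[C@]2(C)C(=O)CC1
F6 | step 19 | 14-(2-methyl-1,3-dioxolan-2-yl) 2-alcohol | CC(=O)OC/C1=C/[C@@H]2OC(=O)[C@H](C)[C@@]2(O)[C@@H](OC(C)=O)[C@H]2C(C)=CC[C@H](C3(C)OCCO3)[C@]2(C)[C@@H](O)CC1
F7 | step 19 | 14-(2-methyl-1,3-dioxolan-2-yl) 2-acetate | CC(=O)OC/C1=C/[C@@H]2OC(=O)[C@H](C)[C@@]2(O)[C@@H](OC(C)=O)[C@H]2C(C)=CC[C@H](C3(C)OCCO3)[C@]2(C)[C@@H](OC(C)=O)CC1
F8 | step 19 | 14-acetyl 2,9,16-triacetate | CC(=O)OC/C1=C/[C@@H]2OC(=O)[C@H](C)[C@@]2(O)[C@@H](OC(C)=O)[C@H]2C(C)=CC[C@H](C(C)=O)[C@]2(C)[C@@H](OC(C)=O)CC1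
F0 | step 20 | none | none
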